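**Retrosynthetic overview**
1. Target 22 ⇐ global desilylation of the tetra-TIPS compound 21. No ring is formed in the route; the phloroglucinol ring is bought as 2,4,6-trihydroxybenzaldehyde (1).
2. C12=C13 (Z) ⇐ Wittig reaction of the γ-silyloxy-(E)-enal 16 with the ylide from (Z)-hex-3-enylphosphonium salt 19. C10=C11 (E) ⇐ Wittig homologation of the α-silyloxy aldehyde 14.
3. C8–C9 bond, C9 stereocentre and C6=C7 (Z) ⇐ one proposed new step: Ni(0)/chiral-NHC reductive coupling of the terminal (E)-diene 10, (TBS-oxy)acetaldehyde 11 and iPr3SiH.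
4. Diene 10 ⇐ cross-metathesis with crotonaldehyde, then methylenation, of the aryl hexenyl ketone 5 ⇐ Grignard addition to aldehyde 2 and oxidation.

Assumption: compounds 1, 3, 6, 8, 11, 15 and 17 are bought. Ar = 2,4,6-tris(triisopropylsilyloxy)phenyl, TIPS = triisopropylsilyl, TBS = tert-butyldimethylsilyl. Numbered building blocks stand on the Reactants line; un-numbered reagents that add atoms stand on the "Reagents that add atoms" line.

**Step 1**
Reactants: 1 2,4,6-trihydroxybenzaldehyde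
Product: 2 2,4,6-tris(triisopropylsilyloxy)benzaldehyde
Conditions: TIPSOTf (3.6 equiv), 2,6-lutidine, CH2Cl2, 0 °C → rt
Reagents that add atoms: triisopropylsilyl trifluoromethanesulfonate, CC(C)[Si](C(C)C)(C(C)C)OS(=O)(=O)C(F)(F)F
Why: O-silylation of phenols with a silyl triflate and a hindered base is fast even for the hydrogen-bonded ortho hydroxyls, and TIPS is chosen because it resists O→O migration in the later anionic steps.

**Step 2**
Reactants: 2 2,4,6-tris(triisopropylsilyloxy)benzaldehyde, 3 pent-4-enylmagnesium bromide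
Product: 4 1-[2,4,6-tris(triisopropylsilyloxy)phenyl]hex-5-en-1-ol (racemic)
Conditions: THF, −78 → −20 °C; then pH 7 buffer
Reagents that add atoms: none
Why: Grignard 1,2-addition of a primary alkylmagnesium halide to an aryl aldehyde; the new benzylic centre is racemic and is removed in step 3.

**Step 3**
Reactants: 4 1-[2,4,6-tris(triisopropylsilyloxy)phenyl]hex-5-en-1-ol
Product: 5 1-[2,4,6-tris(triisopropylsilyloxy)phenyl]hex-5-en-1-one
Conditions: Dess–Martin periodinane, NaHCO3, CH2Cl2, 0 °C → rt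
Reagents that add atoms: none
Why: Dess–Martin oxidation of a secondary benzylic alcohol is neutral and leaves aryl silyl ethers and the terminal alkene untouched.

**Step 4**
Reactants: 5 1-[2,4,6-tris(triisopropylsilyloxy)phenyl]hex-5-en-1-one, 6 (E)-but-2-enal (crotonaldehyde)
Product: 7 (E)-7-oxo-7-[2,4,6-tris(triisopropylsilyloxy)phenyl]hept-2-enal
Conditions: Hoveyda–Grubbs II (5 mol%), crotonaldehyde (5 equiv), CH2Cl2, 40 °C
Reagents that add atoms: none
Why: Olefin cross-metathesis of a terminal (type I) alkene with an electron-poor enal is selective for the cross product and gives the (E)-enal under thermodynamic control.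

**Step 5**
Reactants: 7 (E)-7-oxo-7-[2,4,6-tris(triisopropylsilyloxy)phenyl]hept-2-enal, 8 methyltriphenylphosphonium bromide
Product: 10 (E)-1-[2,4,6-tris(triisopropylsilyloxy)phenyl]octa-5,7-dien-1-one, via methylenetriphenylphosphorane 9 (not isolated)
Conditions: 8, KHMDS, THF, 0 °C; then 7, −78 → 0 °C
Reagents that add atoms: none
Why: Wittig methylenation takes place at the unhindered aldehyde only, because the di-ortho-silyloxy aryl ketone is too shielded to react, and the existing (E)-alkene is not touched.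

**Step 6**
Reactants: 10 (E)-1-[2,4,6-tris(triisopropylsilyloxy)phenyl]octa-5,7-dien-1-one, 11 2-[(tert-butyldimethylsilyl)oxy]acetaldehyde
Product: 12 (6Z,9R)-10-[(tert-butyldimethylsilyl)oxy]-9-[(triisopropylsilyl)oxy]-1-[2,4,6-tris(triisopropylsilyloxy)phenyl]dec-6-en-1-one
Conditions: Ni(cod)2 (10 mol%), new chiral NHC L* [(4R,5R)-1,3-bis(5-tert-butyl-2-isopropylphenyl)-4,5-diphenylimidazolidin-2-ylidene, from its HBF4 salt (12 mol%) and KOtBu (12 mol%); the antipode is used if the facial sense proves opposite], iPr3SiH (2 equiv), slow addition of 11 (1.5 equiv), THF, 0 °C → rt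
Reagents that add atoms: triisopropylsilane, CC(C)[SiH](C(C)C)C(C)C
Why: Proposed new method: an enantioselective, Z-selective, linear 1,4-hydro(hydroxyalkyl)ation of a terminal 1-alkyl-1,3-diene, in which Ni(0)–L* binds the s-cis diene and the aldehyde, oxidative cyclisation joins the unsubstituted diene terminus (C8) to the Re face of the aldehyde inside the C2-symmetric NHC pocket (setting 9R) to give an anti-η3-allyl oxanickelacycle, Si–H σ-bond metathesis cleaves Ni–O (installing the TIPS ether) and leaves an allyl–Ni–H, and C–H reductive elimination at the distal terminus (C5) before anti→syn allyl isomerisation fixes C6=C7 as Z; the closest known reaction types are the racemic Z-selective Ni(0)/NHC three-component coupling of 1,3-dienes, aldehydes and hydrosilanes and the enantioselective Ni/chiral-NHC reductive coupling of alkynes with aldehydes.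

**Step 7**
Reactants: 12 (6Z,9R)-10-[(tert-butyldimethylsilyl)oxy]-9-[(triisopropylsilyl)oxy]-1-[2,4,6-tris(triisopropylsilyloxy)phenyl]dec-6-en-1-one
Product: 13 (6Z,9R)-10-hydroxy-9-[(triisopropylsilyl)oxy]-1-[2,4,6-tris(triisopropylsilyloxy)phenyl]dec-6-en-1-one
Conditions: CSA (0.2 equiv), MeOH/CH2Cl2 1:1, 0 °C
Reagents that add atoms: none
Why: Acid-catalysed methanolysis removes a primary alkyl TBS ether much faster than a secondary alkyl TIPS ether or aryl TIPS ethers (selective desilylation).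

**Step 8**
Reactants: 13 (6Z,9R)-10-hydroxy-9-[(triisopropylsilyl)oxy]-1-[2,4,6-tris(triisopropylsilyloxy)phenyl]dec-6-en-1-one
Product: 14 (2R,4Z)-10-oxo-2-[(triisopropylsilyl)oxy]-10-[2,4,6-tris(triisopropylsilyloxy)phenyl]dec-4-enal
Conditions: Dess–Martin periodinane, NaHCO3, CH2Cl2, 0 °C → rt; used crude
Reagents that add atoms: none
Why: Buffered Dess–Martin oxidation gives the α-silyloxy aldehyde without epimerising C9 and without moving the Z-alkene.

**Step 9**
Reactants: 14 (2R,4Z)-10-oxo-2-[(triisopropylsilyl)oxy]-10-[2,4,6-tris(triisopropylsilyloxy)phenyl]dec-4-enal, 15 2-(triphenylphosphoranylidene)acetaldehyde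
Product: 16 (2E,4R,6Z)-12-oxo-4-[(triisopropylsilyl)oxy]-12-[2,4,6-tris(triisopropylsilyloxy)phenyl]dodeca-2,6-dienal
Conditions: 15 (1.5 equiv), toluene, 70 °C
Reagents that add atoms: none
Why: Wittig reaction with a stabilised formylmethylene ylide is E-selective, base-free (no epimerisation at C9) and stops at the enal because the product is less electrophilic than the α-oxy aldehyde.

**Step 10**
Reactants: 17 (Z)-hex-3-en-1-ol
Product: 18 (Z)-1-iodohex-3-ene
Conditions: I2, PPh3, imidazole, CH2Cl2, 0 °C → rt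
Reagents that add atoms: iodine, II
Why: Appel-type iodination of a primary alcohol proceeds by SN2 on the alkoxyphosphonium ion and does not touch the Z-alkene.

**Step 11**
Reactants: 18 (Z)-1-iodohex-3-ene
Product: 19 [(Z)-hex-3-en-1-yl]triphenylphosphonium iodide
Conditions: PPh3, MeCN, reflux
Reagents that add atoms: triphenylphosphine, c1ccc(cc1)P(c1ccccc1)c1ccccc1
Why: SN2 quaternisation of triphenylphosphine by a primary iodide gives the crystalline phosphonium salt.

**Step 12**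
Reactants: 16 (2E,4R,6Z)-12-oxo-4-[(triisopropylsilyl)oxy]-12-[2,4,6-tris(triisopropylsilyloxy)phenyl]dodeca-2,6-dienal, 19 [(Z)-hex-3-en-1-yl]triphenylphosphonium iodide
Product: 21 (6Z,9R,10E,12Z,15Z)-9-[(triisopropylsilyl)oxy]-1-[2,4,6-tris(triisopropylsilyloxy)phenyl]octadeca-6,10,12,15-tetraen-1-one, via (Z)-hex-3-enylidenetriphenylphosphorane 20 (not isolated)
Conditions: 19, NaHMDS, THF, −78 → −20 °C; then 16, −78 → 0 °C
Reagents that add atoms: none
Why: Salt-free Wittig reaction of a non-stabilised ylide with an enal under kinetic control gives the new C12=C13 bond as Z, while the 10E alkene, C9 and the shielded aryl ketone are unaffected.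

**Step 13**
Reactants: 21 (6Z,9R,10E,12Z,15Z)-9-[(triisopropylsilyl)oxy]-1-[2,4,6-tris(triisopropylsilyloxy)phenyl]octadeca-6,10,12,15-tetraen-1-one
Product: 22 (6Z,9R,10E,12Z,15Z)-9-hydroxy-1-(2,4,6-trihydroxyphenyl)octadeca-6,10,12,15-tetraen-1-one (CNP0107106.1)
Conditions: TBAF/AcOH (1:1, 6 equiv), THF, 0 °C → rt, under Ar
Reagents that add atoms: none
Why: Fluoride-mediated desilylation cleaves the three aryl TIPS ethers quickly and the secondary allylic TIPS ether more slowly under near-neutral buffered conditions that avoid ionising the dienyl carbinol.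

**Compound list**
1 | 2,4,6-trihydroxybenzaldehyde | O=Cc1c(O)cc(O)cc1O | starting material
2 | 2,4,6-tris(triisopropylsilyloxy)benzaldehyde | O=Cc1c(O[Si](C(C)C)(C(C)C)C(C)C)cc(O[Si](C(C)C)(C(C)C)C(C)C)cc1O[Si](C(C)C)(C(C)C)C(C)C | intermediate
3 | pent-4-enylmagnesium bromide | C=CCCC[Mg]Br | starting material
4 | 1-[2,4,6-tris(triisopropylsilyloxy)phenyl]hex-5-en-1-ol (racemic) | C=CCCCC(O)c1c(O[Si](C(C)C)(C(C)C)C(C)C)cc(O[Si](C(C)C)(C(C)C)C(C)C)cc1O[Si](C(C)C)(C(C)C)C(C)C | intermediate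
5 | 1-[2,4,6-tris(triisopropylsilyloxy)phenyl]hex-5-en-1-one | C=CCCCC(=O)c1c(O[Si](C(C)C)(C(C)C)C(C)C)cc(O[Si](C(C)C)(C(C)C)C(C)C)cc1O[Si](C(C)C)(C(C)C)C(C)C | intermediate
6 | (E)-but-2-enal (crotonaldehyde) | C/C=C/C=O | starting material
7 | (E)-7-oxo-7-[2,4,6-tris(triisopropylsilyloxy)phenyl]hept-2-enal | O=C/C=C/CCCC(=O)c1c(O[Si](C(C)C)(C(C)C)C(C)C)cc(O[Si](C(C)C)(C(C)C)C(C)C)cc1O[Si](C(C)C)(C(C)C)C(C)C | intermediate
8 | methyltriphenylphosphonium bromide | C[P+](c1ccccc1)(c1ccccc1)c1ccccc1.[Br-] | starting material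
9 | methylenetriphenylphosphorane | C=P(c1ccccc1)(c1ccccc1)c1ccccc1 | intermediate
10 | (E)-1-[2,4,6-tris(triisopropylsilyloxy)phenyl]octa-5,7-dien-1-one | C=C/C=C/CCCC(=O)c1c(O[Si](C(C)C)(C(C)C)C(C)C)cc(O[Si](C(C)C)(C(C)C)C(C)C)cc1O[Si](C(C)C)(C(C)C)C(C)C | intermediate
11 | 2-[(tert-butyldimethylsilyl)oxy]acetaldehyde | CC(C)(C)[Si](C)(C)OCC=O | starting material
12 | (6Z,9R)-10-[(tert-butyldimethylsilyl)oxy]-9-[(triisopropylsilyl)oxy]-1-[2,4,6-tris(triisopropylsilyloxy)phenyl]dec-6-en-1-one | CC(C)(C)[Si](C)(C)OC[C@H](O[Si](C(C)C)(C(C)C)C(C)C)C/C=C\CCCCC(=O)c1c(O[Si](C(C)C)(C(C)C)C(C)C)cc(O[Si](C(C)C)(C(C)C)C(C)C)cc1O[Si](C(C)C)(C(C)C)C(C)C | intermediate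
13 | (6Z,9R)-10-hydroxy-9-[(triisopropylsilyl)oxy]-1-[2,4,6-tris(triisopropylsilyloxy)phenyl]dec-6-en-1-one | OC[C@H](O[Si](C(C)C)(C(C)C)C(C)C)C/C=C\CCCCC(=O)c1c(O[Si](C(C)C)(C(C)C)C(C)C)cc(O[Si](C(C)C)(C(C)C)C(C)C)cc1O[Si](C(C)C)(C(C)C)C(C)C | intermediate
14 | (2R,4Z)-10-oxo-2-[(triisopropylsilyl)oxy]-10-[2,4,6-tris(triisopropylsilyloxy)phenyl]dec-4-enal | O=C[C@H](O[Si](C(C)C)(C(C)C)C(C)C)C/C=C\CCCCC(=O)c1c(O[Si](C(C)C)(C(C)C)C(C)C)cc(O[Si](C(C)C)(C(C)C)C(C)C)cc1O[Si](C(C)C)(C(C)C)C(C)C | intermediate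
15 | 2-(triphenylphosphoranylidene)acetaldehyde | O=CC=P(c1ccccc1)(c1ccccc1)c1ccccc1 | starting material
16 | (2E,4R,6Z)-12-oxo-4-[(triisopropylsilyl)oxy]-12-[2,4,6-tris(triisopropylsilyloxy)phenyl]dodeca-2,6-dienal | O=C/C=C/[C@H](O[Si](C(C)C)(C(C)C)C(C)C)C/C=C\CCCCC(=O)c1c(O[Si](C(C)C)(C(C)C)C(C)C)cc(O[Si](C(C)C)(C(C)C)C(C)C)cc1O[Si](C(C)C)(C(C)C)C(C)C | intermediate
17 | (Z)-hex-3-en-1-ol | CC/C=C\CCO | starting material
18 | (Z)-1-iodohex-3-ene | CC/C=C\CCI | intermediate
19 | [(Z)-hex-3-en-1-yl]triphenylphosphonium iodide | CC/C=C\CC[P+](c1ccccc1)(c1ccccc1)c1ccccc1.[I-] | intermediate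
20 | (Z)-hex-3-enylidenetriphenylphosphorane | CC/C=C\CC=P(c1ccccc1)(c1ccccc1)c1ccccc1 | intermediate
21 | (6Z,9R,10E,12Z,15Z)-9-[(triisopropylsilyl)oxy]-1-[2,4,6-tris(triisopropylsilyloxy)phenyl]octadeca-6,10,12,15-tetraen-1-one | CC/C=C\C/C=C\C=C\[C@H](O[Si](C(C)C)(C(C)C)C(C)C)C/C=C\CCCCC(=O)c1c(O[Si](C(C)C)(C(C)C)C(C)C)cc(O[Si](C(C)C)(C(C)C)C(C)C)cc1O[Si](C(C)C)(C(C)C)C(C)C | intermediate
22 | (6Z,9R,10E,12Z,15Z)-9-hydroxy-1-(2,4,6-trihydroxyphenyl)octadeca-6,10,12,15-tetraen-1-one | CC/C=C\C/C=C\C=C\[C@H](O)C/C=C\CCCCC(=O)c1c(O)cc(O)cc1O | target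

**Step count**
Total: 13 steps. Longest linear sequence: 11 steps (steps 1–9, 12, 13); steps 10–11 make the phosphonium salt.

**Three steps most likely to fail**

Step 6 (proposed new Ni coupling; risks are low ee, 1,2- versus 1,4-hydride delivery, E/Z erosion, diene oligomerisation). The fallback uses known chemistry, sets out from 2 and comes back at 12. Aldehyde 2 is treated with hex-5-enylmagnesium bromide to give 1-[2,4,6-tris(triisopropylsilyloxy)phenyl]hept-6-en-1-ol F5, which Dess–Martin periodinane oxidises to 1-[2,4,6-tris(triisopropylsilyloxy)phenyl]hept-6-en-1-one F6. Separately, commercial tert-butyldimethylsilyl (R)-glycidyl ether is opened with vinylmagnesium bromide and catalytic CuI to give (R)-1-[(tert-butyldimethylsilyl)oxy]pent-4-en-2-ol F7, and TIPSOTf/2,6-lutidine converts it into (R)-1-[(tert-butyldimethylsilyl)oxy]-2-[(triisopropylsilyl)oxy]pent-4-ene F8. Z-selective cross-metathesis of F6 with excess F8 using a cyclometalated Z-selective ruthenium catalyst then gives 12, with the stereocentre taken from the chiral pool.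

Step 12 (Z-selective Wittig; risks are Z/E mixtures at C12=C13 and enolisation of the enal or ketone by the basic ylide). The fallback sets out from 14 and comes back at 21, bypassing steps 9–12. Takai iodo-olefination (CHI3, CrCl2) of 14 gives (6Z,9R,10E)-11-iodo-9-[(triisopropylsilyl)oxy]-1-[2,4,6-tris(triisopropylsilyloxy)phenyl]undeca-6,10-dien-1-one F9. Copper-catalysed coupling of ethynylmagnesium bromide with (Z)-1-bromopent-2-ene gives (Z)-hept-4-en-1-yne F10. Sonogashira coupling of F9 with F10 (Pd(PPh3)4, CuI, Et3N) gives (6Z,9R,10E,15Z)-9-[(triisopropylsilyl)oxy]-1-[2,4,6-tris(triisopropylsilyloxy)phenyl]octadeca-6,10,15-trien-12-yn-1-one F11. Zn(Cu/Ag) reduction in aqueous methanol reduces only the conjugated alkyne to the cis alkene and gives 21.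

Step 2 (Grignard addition to the doubly ortho-silyloxylated aldehyde; risks are steric blocking and O→O silyl migration to the new alkoxide). The fallback sets out from 1 and comes back at 5, carrying the phenols as non-migrating acetals through the C–C bond formation. MOMCl/iPr2NEt converts 1 into 2,4,6-tris(methoxymethoxy)benzaldehyde F1. Addition of 3 gives 1-[2,4,6-tris(methoxymethoxy)phenyl]hex-5-en-1-ol F2, and Dess–Martin oxidation gives 1-[2,4,6-tris(methoxymethoxy)phenyl]hex-5-en-1-one F3. HCl in MeOH removes the acetals to give 1-(2,4,6-trihydroxyphenyl)hex-5-en-1-one F4, and TIPSOTf/2,6-lutidine then gives 5.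

**Further compounds**
F1 | step 2 | 2,4,6-tris(methoxymethoxy)benzaldehyde | O=Cc1c(OCOC)cc(OCOC)cc1OCOC
F2 | step 2 | 1-[2,4,6-tris(methoxymethoxy)phenyl]hex-5-en-1-ol (racemic) | C=CCCCC(O)c1c(OCOC)cc(OCOC)cc1OCOC
F3 | step 2 | 1-[2,4,6-tris(methoxymethoxy)phenyl]hex-5-en-1-one | C=CCCCC(=O)c1c(OCOC)cc(OCOC)cc1OCOC
F4 | step 2 | 1-(2,4,6-trihydroxyphenyl)hex-5-en-1-one | C=CCCCC(=O)c1c(O)cc(O)cc1O
F5 | step 6 | 1-[2,4,6-tris(triisopropylsilyloxy)phenyl]hept-6-en-1-ol (racemic) | C=CCCCCC(O)c1c(O[Si](C(C)C)(C(C)C)C(C)C)cc(O[Si](C(C)C)(C(C)C)C(C)C)cc1O[Si](C(C)C)(C(C)C)C(C)C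
F6 | step 6 | 1-[2,4,6-tris(triisopropylsilyloxy)phenyl]hept-6-en-1-one | C=CCCCCC(=O)c1c(O[Si](C(C)C)(C(C)C)C(C)C)cc(O[Si](C(C)C)(C(C)C)C(C)C)cc1O[Si](C(C)C)(C(C)C)C(C)C
F7 | step 6 | (R)-1-[(tert-butyldimethylsilyl)oxy]pent-4-en-2-ol | CC(C)(C)[Si](C)(C)OC[C@H](O)CC=C
F8 | step 6 | (R)-1-[(tert-butyldimethylsilyl)oxy]-2-[(triisopropylsilyl)oxy]pent-4-ene | CC(C)(C)[Si](C)(C)OC[C@H](O[Si](C(C)C)(C(C)C)C(C)C)CC=C
F9 | step 12 | (6Z,9R,10E)-11-iodo-9-[(triisopropylsilyl)oxy]-1-[2,4,6-tris(triisopropylsilyloxy)phenyl]undeca-6,10-dien-1-one | I/C=C/[C@H](O[Si](C(C)C)(C(C)C)C(C)C)C/C=C\CCCCC(=O)c1c(O[Si](C(C)C)(C(C)C)C(C)C)cc(O[Si](C(C)C)(C(C)C)C(C)C)cc1O[Si](C(C)C)(C(C)C)C(C)C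
F10 | step 12 | (Z)-hept-4-en-1-yne | CC/C=C\CC#C
F11 | step 12 | (6Z,9R,10E,15Z)-9-[(triisopropylsilyl)oxy]-1-[2,4,6-tris(triisopropylsilyloxy)phenyl]octadeca-6,10,15-trien-12-yn-1-one | CC/C=C\CC#C/C=C/[C@H](O[Si](C(C)C)(C(C)C)C(C)C)C/C=C\CCCCC(=O)c1c(O[Si](C(C)C)(C(C)C)C(C)C)cc(O[Si](C(C)C)(C(C)C)C(C)C)cc1O[Si](C(C)C)(C(C)C)C(C)C
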